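The ring-fusion bond C3a–C8a and both bonds to the cyclopentane carbon C2 (azulene numbering) are made together by a Rh(I)-catalysed allene–alkyne–CO cyclocarbonylation. It exploits the fact that the methyl-bearing quaternary C1 sits in the five-membered ring beside fusion carbon C8a, while the CMe2 carbon C4 sits in the seven-membered ring beside fusion carbon C3a. An ethynyl group on C4 and a 1,1-disubstituted allene terminus (the future C1) four atoms away therefore close both rings at once and turn the allene axis into the C1 stereocentre. The precursor is an acyclic, axially chiral, silyl-protected allenyne.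

Key step: step 11

Remark on numbering: all bicyclic compounds keep the azulene locants fixed in 18 (C1 quaternary carbon, C2 the carbonyl carbon of 18, C3a/C8a fusion carbons, C4 = CMe2, C8 the carbon that ends as C=CH2), also where strict nomenclature would renumber.
Assumption on the chemistry: in step 12 the quaternary C1 flank of the ketone is taken to act as the large group toward the oxazaborolidine.

Step 1
Reactants: 1 isobutyronitrile; 2 5-bromopent-1-ene
Product: 4 2,2-dimethylhept-6-enenitrile, via lithiated isobutyronitrile 3 (not isolated)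
Conditions: LDA, THF, −78 °C; then 2, −78 °C → rt
Reagents that add atoms: none
Why: α-Alkylation of a nitrile-stabilised carbanion, in which the compact lithiated tertiary nitrile displaces the primary bromide by SN2 to build the CMe2 carbon, the nitrile then serving as a latent alkyne that is inert to the organometallic steps that follow.

Step 2
Reactants: 4 2,2-dimethylhept-6-enenitrile
Product: 6 2,2-dimethyl-6-oxohexanenitrile, via secondary ozonide 5 (not isolated)
Conditions: O3, CH2Cl2, −78 °C; then PPh3, −78 °C → rt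
Reagents that add atoms: ozone, O=[O+][O-]
Why: Ozonolysis with reductive work-up cleaves the only alkene to the aldehyde one carbon shorter, the nitrile being inert to ozone and no stereocentre being formed.

Step 3
Reactants: 7 but-3-yn-1-ol
Product: 8 (but-3-yn-1-yloxy)(tert-butyl)diphenylsilane
Conditions: TBDPSCl, imidazole, DMF, rt
Reagents that add atoms: tert-butyl(chloro)diphenylsilane, CC(C)(C)[Si](Cl)(c1ccccc1)c1ccccc1
Why: Imidazole-promoted silylation masks the primary alcohol as a silyl ether that should survive organolithium, copper, hydride, Rh/CO and borane chemistry.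

Step 4
Reactants: 8 (but-3-yn-1-yloxy)(tert-butyl)diphenylsilane; 6 2,2-dimethyl-6-oxohexanenitrile
Product: 10 rac-10-[(tert-butyldiphenylsilyl)oxy]-6-hydroxy-2,2-dimethyldec-7-ynenitrile, via lithium acetylide 9 (not isolated)
Conditions: n-BuLi, THF, −78 °C; then 6, −78 °C; H2O quench
Reagents that add atoms: none
Why: 1,2-Addition of a lithium acetylide to an aldehyde at −78 °C is far faster than attack on the hindered tertiary nitrile, and the racemic carbinol centre is erased in the next step.

Step 5
Reactants: 10 rac-10-[(tert-butyldiphenylsilyl)oxy]-6-hydroxy-2,2-dimethyldec-7-ynenitrile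
Product: 11 10-[(tert-butyldiphenylsilyl)oxy]-2,2-dimethyl-6-oxodec-7-ynenitrile
Conditions: Dess–Martin periodinane, NaHCO3, CH2Cl2, 0 °C → rt
Reagents that add atoms: none
Why: Dess–Martin oxidation of a propargylic alcohol should give the ynone under near-neutral conditions that leave the silyl ether and the nitrile untouched.

Step 6
Reactants: 11 10-[(tert-butyldiphenylsilyl)oxy]-2,2-dimethyl-6-oxodec-7-ynenitrile
Product: 12 (6S)-10-[(tert-butyldiphenylsilyl)oxy]-6-hydroxy-2,2-dimethyldec-7-ynenitrile
Conditions: Ru[(S,S)-TsDPEN](p-cymene) (1 mol%), i-PrOH, rt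
Reagents that add atoms: none
Why: Noyori–Ikariya asymmetric transfer hydrogenation of an alkynyl ketone, in which the (S,S)-Ru hydride attacks the carbonyl face that gives the (S)-propargylic alcohol (the alkynyl group taking the place aryl occupies in aryl ketones) without reducing the C≡C bond.

Step 7
Reactants: 12 (6S)-10-[(tert-butyldiphenylsilyl)oxy]-6-hydroxy-2,2-dimethyldec-7-ynenitrile
Product: 13 (5S)-1-[(tert-butyldiphenylsilyl)oxy]-9-cyano-9-methyldec-3-yn-5-yl methanesulfonate
Conditions: MsCl, Et3N, CH2Cl2, −40 → 0 °C (used crude)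
Reagents that add atoms: methanesulfonyl chloride, CS(=O)(=O)Cl
Why: O-Sulfonylation occurs with retention at carbon and converts the hydroxyl into the leaving group needed for the SN2′ step.

Step 8
Reactants: 13 (5S)-1-[(tert-butyldiphenylsilyl)oxy]-9-cyano-9-methyldec-3-yn-5-yl methanesulfonate
Product: 14 (Sa)-10-[(tert-butyldiphenylsilyl)oxy]-2,2,8-trimethyldeca-6,7-dienenitrile
Conditions: MeMgBr, CuBr·SMe2, LiBr, THF, −70 → −20 °C
Reagents that add atoms: methylmagnesium bromide, C[Mg]Br
Why: anti-SN2′ substitution of a propargylic mesylate by a methylcopper reagent, in which copper attacks the distal alkyne carbon anti to the leaving group and delivers methyl there, so the (S) carbinol centre is transferred into the (Sa) allene axis, while low temperature and the halide-rich monoalkylcopper should limit racemisation.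

Step 9
Reactants: 14 (Sa)-10-[(tert-butyldiphenylsilyl)oxy]-2,2,8-trimethyldeca-6,7-dienenitrile
Product: 16 (Sa)-10-[(tert-butyldiphenylsilyl)oxy]-2,2,8-trimethyldeca-6,7-dienal, via aluminium aldimine 15 (not isolated)
Conditions: DIBAL-H, CH2Cl2, −78 °C; then 1 M aq. tartaric acid, 0 °C
Reagents that add atoms: water, O
Why: Partial reduction of a nitrile by DIBAL-H stops at the N-aluminated aldimine, which hydrolyses to the α-quaternary aldehyde on work-up, while the allene and the silyl ether should not react at −78 °C.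

Step 10
Reactants: 16 (Sa)-10-[(tert-butyldiphenylsilyl)oxy]-2,2,8-trimethyldeca-6,7-dienal
Product: 17 tert-butyldiphenyl{[(Sa)-3,9,9-trimethylundeca-3,4-dien-10-yn-1-yl]oxy}silane
Conditions: dimethyl (1-diazo-2-oxopropyl)phosphonate, K2CO3, MeOH, 0 °C → rt
Reagents that add atoms: dimethyl (1-diazo-2-oxopropyl)phosphonate, COP(=O)(OC)C(=[N+]=[N-])C(C)=O
Why: Seyferth–Gilbert homologation in its Ohira–Bestmann form turns the non-enolisable aldehyde into the terminal alkyne under conditions too mild to isomerise or racemise the trialkylallene, so the alkyne appears only after all acetylide and copper chemistry is finished.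

Step 11
Reactants: 17 tert-butyldiphenyl{[(Sa)-3,9,9-trimethylundeca-3,4-dien-10-yn-1-yl]oxy}silane
Product: 18 (1S)-1-{2-[(tert-butyldiphenylsilyl)oxy]ethyl}-1,4,4-trimethyl-4,5,6,7-tetrahydroazulen-2(1H)-one
Conditions: [Rh(CO)2Cl]2 (5 mol%), CO (1 atm), toluene (0.02 M), 90 °C
Reagents that add atoms: carbon monoxide, [C-]#[O+]
Why: Rh(I) binds the alkyne and, through the four-atom tether, the distal allene π bond; oxidative cyclometallation joins the internal alkyne carbon to the central allene carbon to give a rhodacyclopentene, and CO insertion followed by reductive elimination completes the cyclopentenone (allenic Pauson–Khand reaction, a [2+2+1] cyclocarbonylation). The closest known reaction type is the Rh(I)-catalysed cyclocarbonylation of allenynes with a four-atom tether to bicyclo[5.3.0]decadienones, including axially chiral allenes. The cycloheptene closes in the cyclometallation event as a seven-membered ring that keeps the proximal allene C=C, necessarily as a Z ring alkene, so the new bond forms on the tether side; the cyclopentenone closes by the formal [2+2+1] union of alkyne, distal C=C and CO. The only new stereocentre, C1, is set by the allene axis, because Rh and then the acyl carbon attach to the distal terminus on the π face toward which the tether points, so (Sa)-17 should give (1S)-18 without an external control element. The step needs distal rather than proximal π-bond selectivity, which Rh(I) with this tether length secures, and carbonylation faster than β-hydride loss from the rhodacycle, which the CO atmosphere, dilution and the Thorpe–Ingold effect of the propargylic gem-dimethyl group favour.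

Step 12
Reactants: 18 (1S)-1-{2-[(tert-butyldiphenylsilyl)oxy]ethyl}-1,4,4-trimethyl-4,5,6,7-tetrahydroazulen-2(1H)-one
Product: 19 (1S,2S)-1-{2-[(tert-butyldiphenylsilyl)oxy]ethyl}-1,4,4-trimethyl-1,2,4,5,6,7-hexahydroazulen-2-ol (OH cis to the C1 methyl)
Conditions: (R)-2-methyl-CBS-oxazaborolidine (0.5 equiv), catecholborane, toluene, −78 → −40 °C
Reagents that add atoms: none
Why: Corey–Bakshi–Shibata reduction, in which the oxazaborolidine binds the carbonyl oxygen on the side of the small vinylic CH flank and delivers hydride 1,2 to the face carrying the silyloxyethyl arm, so the C2 hydroxyl should end cis to the C1 methyl under catalyst control, the substrate's own bias (CH3 against CH2CH2OSi) being small.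

Step 13
Reactants: 19 (1S,2S)-1-{2-[(tert-butyldiphenylsilyl)oxy]ethyl}-1,4,4-trimethyl-1,2,4,5,6,7-hexahydroazulen-2-ol
Product: 20 (1S,2S)-1-{2-[(tert-butyldiphenylsilyl)oxy]ethyl}-1,4,4-trimethyl-1,2,4,5,6,7-hexahydroazulen-2-yl formate
Conditions: acetic formic anhydride (preformed), pyridine, CH2Cl2, 0 °C (used crude)
Reagents that add atoms: acetic formic anhydride, CC(=O)OC=O
Why: O-Formylation of the hindered secondary alcohol by the small mixed anhydride proceeds with retention and installs the internal hydride source for the next step.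

Step 14
Reactants: 20 (1S,2S)-1-{2-[(tert-butyldiphenylsilyl)oxy]ethyl}-1,4,4-trimethyl-1,2,4,5,6,7-hexahydroazulen-2-yl formate
Product: 21 (1R,3aS)-1-{2-[(tert-butyldiphenylsilyl)oxy]ethyl}-1,4,4-trimethyl-1,3a,4,5,6,7-hexahydroazulene (H-3a cis to the silyloxyethyl arm)
Conditions: Pd(OAc)2 (5 mol%), n-Bu3P (10 mol%), THF, rt → 40 °C
Reagents that add atoms: none
Why: Palladium-catalysed hydrogenolysis of an allylic formate, in which Pd(0) ionises the formate with inversion, loss of CO2 gives a palladium hydride, and hydride passes from the metal face to the more substituted allyl terminus C3a, so H-3a should enter anti to the departed formate (cis to the arm) while the oxygen is removed and the alkene moves to C2=C3, as known for setting ring-fusion centres from allylic formates.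

Step 15
Reactants: 21 (1R,3aS)-1-{2-[(tert-butyldiphenylsilyl)oxy]ethyl}-1,4,4-trimethyl-1,3a,4,5,6,7-hexahydroazulene
Product: 22 (1S,3aS)-1-{2-[(tert-butyldiphenylsilyl)oxy]ethyl}-1,4,4-trimethyl-1,2,3,3a,4,5,6,7-octahydroazulene
Conditions: RhCl(PPh3)3 (5 mol%), H2 (1 atm), benzene/EtOH, rt
Reagents that add atoms: none
Why: Homogeneous hydrogenation with Wilkinson's catalyst reduces the unhindered cis-disubstituted cyclopentene far faster than the trisubstituted C8=C8a alkene flanked by two fully substituted carbons, which is kept for hydroboration, and no stereocentre is formed.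

Step 16
Reactants: 22 (1S,3aS)-1-{2-[(tert-butyldiphenylsilyl)oxy]ethyl}-1,4,4-trimethyl-1,2,3,3a,4,5,6,7-octahydroazulene
Product: 24 (1S,3aR,8S,8aR)-1-{2-[(tert-butyldiphenylsilyl)oxy]ethyl}-1,4,4-trimethyldecahydroazulen-8-ol, via alkylborane 23 (not isolated)
Conditions: BH3·THF, THF, 0 °C → rt; then aq. NaOH, 30% H2O2, 0 °C → rt
Reagents that add atoms: hydrogen peroxide, OO
Why: Hydroboration–oxidation (syn, anti-Markovnikov) puts boron on the less substituted C8 and hydrogen on C8a from the alkene face that carries H-3a, the opposite face being screened by C4 with its gem-dimethyl group and by the C1 methyl, so the ring fusion should become cis with H-8a cis to H-3a and to the arm, the C8 carbinol configuration being irrelevant.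

Step 17
Reactants: 24 (1S,3aR,8S,8aR)-1-{2-[(tert-butyldiphenylsilyl)oxy]ethyl}-1,4,4-trimethyldecahydroazulen-8-ol
Product: 25 (1S,3aR,8aR)-1-{2-[(tert-butyldiphenylsilyl)oxy]ethyl}-1,4,4-trimethyloctahydroazulen-8(1H)-one
Conditions: Dess–Martin periodinane, NaHCO3, CH2Cl2, 0 °C → rt
Reagents that add atoms: none
Why: Buffered Dess–Martin oxidation converts the secondary alcohol into the ketone under non-enolising conditions, so the adjacent C8a centre should not epimerise.

Step 18
Reactants: 25 (1S,3aR,8aR)-1-{2-[(tert-butyldiphenylsilyl)oxy]ethyl}-1,4,4-trimethyloctahydroazulen-8(1H)-one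
Product: 26 (1S,3aR,8aS)-1-{2-[(tert-butyldiphenylsilyl)oxy]ethyl}-1,4,4-trimethyl-8-methylidenedecahydroazulene
Conditions: Zn, CH2Br2, TiCl4, THF/CH2Cl2, 0 °C → rt
Reagents that add atoms: dibromomethane, BrCBr
Why: Takai–Lombardo methylenation with the non-basic Zn/CH2Br2/TiCl4 reagent converts the hindered, enolisable ketone into the exocyclic alkene without epimerising C8a, where a basic ylide might enolise the ketone.

Step 19
Reactants: 26 (1S,3aR,8aS)-1-{2-[(tert-butyldiphenylsilyl)oxy]ethyl}-1,4,4-trimethyl-8-methylidenedecahydroazulene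
Product: 27 2-[(1S,3aR,8aS)-1,4,4-trimethyl-8-methylidenedecahydroazulen-1-yl]ethan-1-ol
Conditions: TBAF, THF, rt
Reagents that add atoms: none
Why: Fluoride-induced desilylation, driven by the strong Si–F bond, frees the primary alcohol, and nothing else in the molecule is fluoride-labile.

Step 20
Reactants: 27 2-[(1S,3aR,8aS)-1,4,4-trimethyl-8-methylidenedecahydroazulen-1-yl]ethan-1-ol
Product: 28 2-[(1S,3aR,8aS)-1,4,4-trimethyl-8-methylidenedecahydroazulen-1-yl]acetic acid
Conditions: PhI(OAc)2, TEMPO (cat.), MeCN/H2O, rt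
Reagents that add atoms: water, O
Why: Oxoammonium (TEMPO/PhI(OAc)2) oxidation in aqueous acetonitrile takes the primary alcohol through the aldehyde hydrate to the acid and should leave the 1,1-disubstituted alkene alone.

Step 21
Reactants: 28 2-[(1S,3aR,8aS)-1,4,4-trimethyl-8-methylidenedecahydroazulen-1-yl]acetic acid; 29 (R)-4-benzyloxazolidin-2-one
Product: 31 (4R)-4-benzyl-3-{2-[(1S,3aR,8aS)-1,4,4-trimethyl-8-methylidenedecahydroazulen-1-yl]acetyl}oxazolidin-2-one, via mixed pivalic anhydride 30 (not isolated)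
Conditions: PivCl, Et3N, THF, −20 °C; then 29, LiCl, rt
Reagents that add atoms: none
Why: N-Acylation of the oxazolidinone through the mixed pivalic anhydride, in which the nucleophile attacks the less hindered acyl carbon, attaches the chiral controller for the next step.

Step 22
Reactants: 31 (4R)-4-benzyl-3-{2-[(1S,3aR,8aS)-1,4,4-trimethyl-8-methylidenedecahydroazulen-1-yl]acetyl}oxazolidin-2-one; 32 furan-2(5H)-one
Product: 34 (4R)-4-benzyl-3-{(2R)-2-[(3R)-5-oxooxolan-3-yl]-2-[(1R,3aR,8aS)-1,4,4-trimethyl-8-methylidenedecahydroazulen-1-yl]acetyl}oxazolidin-2-one, via sodium enolate 33 (not isolated)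
Conditions: NaHMDS, THF, −78 °C; then 32, −78 → −40 °C; AcOH quench
Reagents that add atoms: none
Why: Auxiliary-controlled Michael addition of a chelated (Z)-imide enolate to a butenolide, in which the acceptor approaches the enolate face opposite the benzyl group of the (R)-auxiliary (setting the acyl α-carbon as R) and an open synclinal transition state, with the bulky azulenyl group anti to the lactone α-carbon and the enolate hydrogen over the ring, is expected to give the (3R) lactone carbon.

Step 23
Reactants: 34 (4R)-4-benzyl-3-{(2R)-2-[(3R)-5-oxooxolan-3-yl]-2-[(1R,3aR,8aS)-1,4,4-trimethyl-8-methylidenedecahydroazulen-1-yl]acetyl}oxazolidin-2-one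
Product: 35 (4R)-4-{(1R)-2-hydroxy-1-[(1R,3aR,8aS)-1,4,4-trimethyl-8-methylidenedecahydroazulen-1-yl]ethyl}oxolan-2-one
Conditions: NaBH4, THF/H2O (4:1), 0 °C → rt
Reagents that add atoms: none
Why: Reductive removal of the auxiliary, in which NaBH4 in wet THF reduces the activated exocyclic imide carbonyl to the primary alcohol faster than the γ-lactone and releases the oxazolidinone without touching a stereocentre.

Step 24
Reactants: 35 (4R)-4-{(1R)-2-hydroxy-1-[(1R,3aR,8aS)-1,4,4-trimethyl-8-methylidenedecahydroazulen-1-yl]ethyl}oxolan-2-one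
Product: 36 (2R)-2-[(3R)-5-oxooxolan-3-yl]-2-[(1R,3aR,8aS)-1,4,4-trimethyl-8-methylidenedecahydroazulen-1-yl]ethyl acetate (CNP0235949.1)
Conditions: Ac2O, pyridine, DMAP (cat.), CH2Cl2, rt
Reagents that add atoms: acetic anhydride, CC(=O)OC(C)=O
Why: DMAP-catalysed acylation of the primary alcohol gives the acetate, the γ-lactone and the exocyclic alkene being inert.

Compound list
1 | isobutyronitrile | CC(C)C#N | starting material
2 | 5-bromopent-1-ene | C=CCCCBr | starting material
3 | lithiated isobutyronitrile | CC(C)([Li])C#N | intermediate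
4 | 2,2-dimethylhept-6-enenitrile | N#CC(C)(C)CCCC=C | intermediate
5 | 2,2-dimethyl-5-(1,2,4-trioxolan-3-yl)pentanenitrile (secondary ozonide) | N#CC(C)(C)CCCC1OCOO1 | intermediate
6 | 2,2-dimethyl-6-oxohexanenitrile | N#CC(C)(C)CCCC=O | intermediate
7 | but-3-yn-1-ol | C#CCCO | starting material
8 | (but-3-yn-1-yloxy)(tert-butyl)diphenylsilane | C#CCCO[Si](c1ccccc1)(c1ccccc1)C(C)(C)C | intermediate
9 | lithium acetylide of 8 | [Li]C#CCCO[Si](c1ccccc1)(c1ccccc1)C(C)(C)C | intermediate
10 | rac-10-[(tert-butyldiphenylsilyl)oxy]-6-hydroxy-2,2-dimethyldec-7-ynenitrile | N#CC(C)(C)CCCC(O)C#CCCO[Si](c1ccccc1)(c1ccccc1)C(C)(C)C | intermediate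
11 | 10-[(tert-butyldiphenylsilyl)oxy]-2,2-dimethyl-6-oxodec-7-ynenitrile | N#CC(C)(C)CCCC(=O)C#CCCO[Si](c1ccccc1)(c1ccccc1)C(C)(C)C | intermediate
12 | (6S)-10-[(tert-butyldiphenylsilyl)oxy]-6-hydroxy-2,2-dimethyldec-7-ynenitrile | N#CC(C)(C)CCC[C@H](O)C#CCCO[Si](c1ccccc1)(c1ccccc1)C(C)(C)C | intermediate
13 | (5S)-1-[(tert-butyldiphenylsilyl)oxy]-9-cyano-9-methyldec-3-yn-5-yl methanesulfonate | N#CC(C)(C)CCC[C@H](OS(C)(=O)=O)C#CCCO[Si](c1ccccc1)(c1ccccc1)C(C)(C)C | intermediate
14 | (Sa)-10-[(tert-butyldiphenylsilyl)oxy]-2,2,8-trimethyldeca-6,7-dienenitrile | N#CC(C)(C)CCCC([H])=[C@@]=C(C)CCO[Si](c1ccccc1)(c1ccccc1)C(C)(C)C | intermediate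
15 | N-(diisobutylaluminio) aldimine of 14 | CC(C)C[Al](CC(C)C)/N=C/C(C)(C)CCCC([H])=[C@@]=C(C)CCO[Si](c1ccccc1)(c1ccccc1)C(C)(C)C | intermediate
16 | (Sa)-10-[(tert-butyldiphenylsilyl)oxy]-2,2,8-trimethyldeca-6,7-dienal | O=CC(C)(C)CCCC([H])=[C@@]=C(C)CCO[Si](c1ccccc1)(c1ccccc1)C(C)(C)C | intermediate
17 | tert-butyldiphenyl{[(Sa)-3,9,9-trimethylundeca-3,4-dien-10-yn-1-yl]oxy}silane (allenyne, key-step precursor) | C#CC(C)(C)CCCC([H])=[C@@]=C(C)CCO[Si](c1ccccc1)(c1ccccc1)C(C)(C)C | intermediate
18 | (1S)-1-{2-[(tert-butyldiphenylsilyl)oxy]ethyl}-1,4,4-trimethyl-4,5,6,7-tetrahydroazulen-2(1H)-one (key-step product) | O=C1C=C2C(C)(C)CCCC=C2[C@]1(C)CCO[Si](c3ccccc3)(c3ccccc3)C(C)(C)C | intermediate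
19 | (1S,2S)-1-{2-[(tert-butyldiphenylsilyl)oxy]ethyl}-1,4,4-trimethyl-1,2,4,5,6,7-hexahydroazulen-2-ol | O[C@H]1C=C2C(C)(C)CCCC=C2[C@]1(C)CCO[Si](c3ccccc3)(c3ccccc3)C(C)(C)C | intermediate
20 | (1S,2S)-1-{2-[(tert-butyldiphenylsilyl)oxy]ethyl}-1,4,4-trimethyl-1,2,4,5,6,7-hexahydroazulen-2-yl formate | O=CO[C@H]1C=C2C(C)(C)CCCC=C2[C@]1(C)CCO[Si](c3ccccc3)(c3ccccc3)C(C)(C)C | intermediate
21 | (1R,3aS)-1-{2-[(tert-butyldiphenylsilyl)oxy]ethyl}-1,4,4-trimethyl-1,3a,4,5,6,7-hexahydroazulene | C1=C[C@H]2C(C)(C)CCCC=C2[C@]1(C)CCO[Si](c3ccccc3)(c3ccccc3)C(C)(C)C | intermediate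
22 | (1S,3aS)-1-{2-[(tert-butyldiphenylsilyl)oxy]ethyl}-1,4,4-trimethyl-1,2,3,3a,4,5,6,7-octahydroazulene | C1C[C@H]2C(C)(C)CCCC=C2[C@]1(C)CCO[Si](c3ccccc3)(c3ccccc3)C(C)(C)C | intermediate
23 | monoalkylborane from 22 (boron on C8, cis to H-8a) | B[C@H]1CCCC(C)(C)[C@@H]2CC[C@@](C)(CCO[Si](c3ccccc3)(c3ccccc3)C(C)(C)C)[C@H]12 | intermediate
24 | (1S,3aR,8S,8aR)-1-{2-[(tert-butyldiphenylsilyl)oxy]ethyl}-1,4,4-trimethyldecahydroazulen-8-ol | O[C@H]1CCCC(C)(C)[C@@H]2CC[C@@](C)(CCO[Si](c3ccccc3)(c3ccccc3)C(C)(C)C)[C@H]12 | intermediate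
25 | (1S,3aR,8aR)-1-{2-[(tert-butyldiphenylsilyl)oxy]ethyl}-1,4,4-trimethyloctahydroazulen-8(1H)-one | O=C1CCCC(C)(C)[C@@H]2CC[C@@](C)(CCO[Si](c3ccccc3)(c3ccccc3)C(C)(C)C)[C@H]12 | intermediate
26 | (1S,3aR,8aS)-1-{2-[(tert-butyldiphenylsilyl)oxy]ethyl}-1,4,4-trimethyl-8-methylidenedecahydroazulene | C=C1CCCC(C)(C)[C@@H]2CC[C@@](C)(CCO[Si](c3ccccc3)(c3ccccc3)C(C)(C)C)[C@H]12 | intermediate
27 | 2-[(1S,3aR,8aS)-1,4,4-trimethyl-8-methylidenedecahydroazulen-1-yl]ethan-1-ol | C=C1CCCC(C)(C)[C@@H]2CC[C@@](C)(CCO)[C@H]12 | intermediate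
28 | 2-[(1S,3aR,8aS)-1,4,4-trimethyl-8-methylidenedecahydroazulen-1-yl]acetic acid | C=C1CCCC(C)(C)[C@@H]2CC[C@@](C)(CC(=O)O)[C@H]12 | intermediate
29 | (R)-4-benzyloxazolidin-2-one | O=C1N[C@H](Cc2ccccc2)CO1 | starting material
30 | mixed pivalic anhydride of 28 | C=C1CCCC(C)(C)[C@@H]2CC[C@@](C)(CC(=O)OC(=O)C(C)(C)C)[C@H]12 | intermediate
31 | (4R)-4-benzyl-3-{2-[(1S,3aR,8aS)-1,4,4-trimethyl-8-methylidenedecahydroazulen-1-yl]acetyl}oxazolidin-2-one | C=C1CCCC(C)(C)[C@@H]2CC[C@@](C)(CC(=O)N3[C@H](Cc4ccccc4)COC3=O)[C@H]12 | intermediate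
32 | furan-2(5H)-one | O=C1OCC=C1 | starting material
33 | sodium (Z)-enolate of 31 | C=C1CCCC(C)(C)[C@@H]2CC[C@@](C)(/C=C(\[O-])N3[C@H](Cc4ccccc4)COC3=O)[C@H]12.[Na+] | intermediate
34 | (4R)-4-benzyl-3-{(2R)-2-[(3R)-5-oxooxolan-3-yl]-2-[(1R,3aR,8aS)-1,4,4-trimethyl-8-methylidenedecahydroazulen-1-yl]acetyl}oxazolidin-2-one | C=C1CCCC(C)(C)[C@@H]2CC[C@@](C)([C@H](C(=O)N3[C@H](Cc4ccccc4)COC3=O)[C@@H]5COC(=O)C5)[C@H]12 | intermediate
35 | (4R)-4-{(1R)-2-hydroxy-1-[(1R,3aR,8aS)-1,4,4-trimethyl-8-methylidenedecahydroazulen-1-yl]ethyl}oxolan-2-one | C=C1CCCC(C)(C)[C@@H]2CC[C@@](C)([C@H](CO)[C@@H]3COC(=O)C3)[C@H]12 | intermediate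
36 | (2R)-2-[(3R)-5-oxooxolan-3-yl]-2-[(1R,3aR,8aS)-1,4,4-trimethyl-8-methylidenedecahydroazulen-1-yl]ethyl acetate | C=C1CCCC(C)(C)[C@@H]2CC[C@@](C)([C@H](COC(C)=O)[C@@H]3COC(=O)C3)[C@H]12 | target

Total step count: 24.
Longest linear sequence: 23 steps (steps 1, 2 and 4–24; step 3 is the only off-line step).

Steps most likely to fail

Step 11. Cyclometallation onto the fully substituted allene terminus may be slow, so the terminal alkyne could be consumed by Rh-mediated C–H pathways (dimerisation, oligomerisation) before the rhodacycle forms and carbonylates. The fallback redesigns the substrate so that the alkyne terminus is blocked. It sets out from 17: deprotonation (n-BuLi, THF, −78 °C) and trapping with TMSCl should give the trimethylsilyl alkyne F1. The same Rh(I)/CO cyclocarbonylation, now on an internal 1-silylalkyne (a well-documented substrate class for seven-membered-ring allenic cyclocarbonylation), should give the α-silyl dienone F2. Protodesilylation of the α-silyl enone with K2CO3 in MeOH (which leaves the TBDPS ether) comes back to the route at 18.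

Step 14. Hydride may be transferred to a terminal carbon of the extended (pentadienyl) palladium intermediate instead of C3a, or the intermediate may lose a β-hydrogen to give a triene; ionisation is also slowed because palladium must approach the face bearing the silyloxyethyl arm. The fallback replaces steps 12–14 by a hydrazone reduction with alkene transposition. It sets out from 18: condensation with TsNHNH2 (EtOH, cat. AcOH, 60 °C) should give the tosylhydrazone F3. Catecholborane (CHCl3, 0 °C), then NaOAc·3H2O at reflux, adds hydride to C2 anti to the arm; the resulting allylic diazene loses N2 in a retro-ene step that delivers hydrogen to C3a on the arm face and moves the alkene to C2=C3. This comes back to the route at 21. Facial control here rests on the substrate alone and is expected to be weaker than in the main route.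

Step 22. Facial selectivity at the butenolide may be poor (wrong relative topicity at the lactone carbon), or the hindered enolate may take a proton from the butenolide γ-CH2 instead of adding. The fallback moves control of the lactone carbon to the acceptor. It sets out from 31: the same sodium enolate is added to (5S)-5-{[(1S,2R,5S)-5-methyl-2-(propan-2-yl)cyclohexyl]oxy}furan-2(5H)-one, O=C1C=C[C@@H](O[C@H]2C[C@@H](C)CC[C@@H]2C(C)C)O1, which accepts nucleophiles trans to the alkoxy group and should give the menthyloxy lactone adduct F4. Mild acid hydrolysis of the acetal (1 M HCl, THF, rt) should give the lactol F5. NaBH4 in wet THF then reduces both the ring-opened aldehyde and the imide, and acidification closes the γ-lactone, coming back to the route at 35.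

Further compounds
F1 | step 11 | tert-butyldiphenyl{[(Sa)-3,9,9-trimethyl-11-(trimethylsilyl)undeca-3,4-dien-10-yn-1-yl]oxy}silane | C[Si](C)(C)C#CC(C)(C)CCCC([H])=[C@@]=C(C)CCO[Si](c1ccccc1)(c1ccccc1)C(C)(C)C
F2 | step 11 | (1S)-1-{2-[(tert-butyldiphenylsilyl)oxy]ethyl}-1,4,4-trimethyl-3-(trimethylsilyl)-4,5,6,7-tetrahydroazulen-2(1H)-one | O=C1C([Si](C)(C)C)=C2C(C)(C)CCCC=C2[C@]1(C)CCO[Si](c3ccccc3)(c3ccccc3)C(C)(C)C
F3 | step 14 | N'-[(1S)-1-{2-[(tert-butyldiphenylsilyl)oxy]ethyl}-1,4,4-trimethyl-4,5,6,7-tetrahydroazulen-2(1H)-ylidene]-4-methylbenzenesulfonohydrazide | Cc1ccc(cc1)S(=O)(=O)N/N=C3\C=C2C(C)(C)CCCC=C2[C@]3(C)CCO[Si](c4ccccc4)(c4ccccc4)C(C)(C)C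
F4 | step 22 | (4R)-4-benzyl-3-{(2R)-2-[(2S,3R)-2-{[(1S,2R,5S)-5-methyl-2-(propan-2-yl)cyclohexyl]oxy}-5-oxooxolan-3-yl]-2-[(1R,3aR,8aS)-1,4,4-trimethyl-8-methylidenedecahydroazulen-1-yl]acetyl}oxazolidin-2-one | C=C1CCCC(C)(C)[C@@H]2CC[C@@](C)([C@H](C(=O)N3[C@H](Cc4ccccc4)COC3=O)[C@@H]5[C@@H](O[C@H]6C[C@@H](C)CC[C@@H]6C(C)C)OC(=O)C5)[C@H]12
F5 | step 22 | (4R)-4-benzyl-3-{(2R)-2-[(3R)-2-hydroxy-5-oxooxolan-3-yl]-2-[(1R,3aR,8aS)-1,4,4-trimethyl-8-methylidenedecahydroazulen-1-yl]acetyl}oxazolidin-2-one (lactol, both anomers) | C=C1CCCC(C)(C)[C@@H]2CC[C@@](C)([C@H](C(=O)N3[C@H](Cc4ccccc4)COC3=O)[C@@H]5C(O)OC(=O)C5)[C@H]12
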